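**Retrosynthetic overview**
1. Target 28 ⇐ inversion at C3 of the cis-bromohydrin 26 ⇐ α′-bromination and 1,2-reduction of spiro-dienone 23 ⇐ MeLi addition and enone transposition of spiro vinylogous ester 21.
2. Key disconnection C6–C11: Pd-catalysed enantioselective ring-closing allylic alkylation of silyl enol ether 20, which closes ring B and sets the spiro quaternary centre; the tetrasubstituted vinyl bromide is carried in ready-made.
3. C6–C7: kinetic enolate alkylation joining ring-A vinylogous ester 10 with the C7–C11 bis-electrophile 17.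
4. 10 ⇐ dimedone ⇐ mesityl oxide (from acetone) + dimethyl malonate (from malonic acid); 17 ⇐ 4-bromobut-1-yne by carboxylation, syn-carbocupration/bromination, reduction and carbonate formation.
5. Ring order: ring A first (Michael–Claisen), ring B second (Pd spirocyclisation).

Assumption: the spiro[5.5]undecane core is numbered C1–C5 (ring A, methyl on C1), C6 (spiro), C7–C11 (ring B, methyl on C9, bromine on C10); the target is then (3S,4S,6S), with Br at C4 cis to C11 and trans to OH.

**Step 1**
Reactants: 1 acetone (2 equiv)
Product: 3 mesityl oxide (4-methylpent-3-en-2-one), via diacetone alcohol 2 (not isolated)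
Conditions: Ba(OH)2 (cat.), reflux (Soxhlet); then I2 (cat.), distil
Reagents that add atoms: none
Why: Base-catalysed aldol addition of acetone followed by iodine-catalysed dehydration (aldol condensation) gives the conjugated enone; no stereocentre.

**Step 2**
Reactants: 4 malonic acid
Product: 5 dimethyl malonate
Conditions: MeOH, H2SO4 (cat.), reflux
Reagents that add atoms: methanol (CO)
Why: Fischer esterification driven by excess methanol, well below the decarboxylation temperature of malonic acid; no stereocentre.

**Step 3**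
Reactants: 3 mesityl oxide; 5 dimethyl malonate
Product: 7 methyl 2,2-dimethyl-4,6-dioxocyclohexane-1-carboxylate, via Michael adduct 6 (not isolated)
Conditions: NaOMe, MeOH, reflux; then 2 M HCl, 0 °C
Reagents that add atoms: none
Why: Michael addition of the malonate anion to the enone, then Claisen (Dieckmann-type) cyclisation of the methyl ketone onto one ester gives the stabilised dione enolate, released by cold acidification; the ring CH is epimerisable and is removed in step 4.

**Step 4**
Reactants: 7 methyl 2,2-dimethyl-4,6-dioxocyclohexane-1-carboxylate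
Product: 9 dimedone (5,5-dimethylcyclohexane-1,3-dione), via keto acid 8 (not isolated)
Conditions: 2 M KOH (aq), reflux; then conc. HCl, reflux
Reagents that add atoms: none
Why: Saponification followed by acid-promoted decarboxylation of the β-keto acid (classical dimedone synthesis); no stereocentre.

**Step 5**
Reactants: 9 dimedone
Product: 10 3-(2-methylpropoxy)-5,5-dimethylcyclohex-2-en-1-one
Conditions: i-BuOH, TsOH·H2O (cat.), toluene, reflux, Dean–Stark
Reagents that add atoms: 2-methylpropan-1-ol (CC(C)CO)
Why: Acid-catalysed enol etherification with azeotropic removal of water gives the vinylogous ester, which masks the future C3 carbonyl and leaves C6 as the kinetic α′ site.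

**Step 6**
Reactants: 11 4-bromobut-1-yne
Product: 13 methyl 5-bromopent-2-ynoate, via lithium acetylide 12 (not isolated)
Conditions: LDA, THF, –78 °C; then ClCO2Me, –78 → 0 °C
Reagents that add atoms: methyl chloroformate (COC(Cl)=O)
Why: Deprotonation of the terminal alkyne is far faster than attack on the primary bromide at –78 °C, and the acetylide is C-acylated by the chloroformate (alkyne carboxylation).

**Step 7**
Reactants: 13 methyl 5-bromopent-2-ynoate
Product: 15 methyl (2E)-2,5-dibromo-3-methylpent-2-enoate, via alkenylcuprate 14 (not isolated)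
Conditions: Me2CuLi (from CuI, 2 MeLi), THF, –78 °C, 30 min; then NBS, –78 °C; aq. NH4Cl
Reagents that add atoms: lithium dimethylcuprate ([Li+].C[Cu-]C); N-bromosuccinimide (O=C1CCC(=O)N1Br)
Why: syn-Carbocupration (conjugate addition) of the ynoate at –78 °C gives a configurationally stable α-cuprio enoate with Me and Cu cis, and bromination with retention fixes the tetrasubstituted alkene geometry (CH2CH2Br cis to the ester carbon) that ring B needs.

**Step 8**
Reactants: 15 methyl (2E)-2,5-dibromo-3-methylpent-2-enoate
Product: 16 (2E)-2,5-dibromo-3-methylpent-2-en-1-ol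
Conditions: DIBAL-H (2.2 equiv), CH2Cl2, –78 °C; Rochelle salt
Reagents that add atoms: none
Why: DIBAL-H 1,2-reduction of the enoate to the allylic alcohol at –78 °C leaves both C–Br bonds and the alkene geometry untouched.

**Step 9**
Reactants: 16 (2E)-2,5-dibromo-3-methylpent-2-en-1-ol
Product: 17 tert-butyl (2E)-2,5-dibromo-3-methylpent-2-en-1-yl carbonate
Conditions: Boc2O, DMAP (10 mol %), CH2Cl2, 0 → 23 °C
Reagents that add atoms: di-tert-butyl dicarbonate (CC(C)(C)OC(=O)OC(=O)OC(C)(C)C)
Why: DMAP-catalysed O-acylation gives the allylic tert-butyl carbonate, a leaving group for Pd that is too hindered to be attacked by LDA or a lithium enolate at low temperature.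

**Step 10**
Reactants: 10 3-(2-methylpropoxy)-5,5-dimethylcyclohex-2-en-1-one; 17 tert-butyl (2E)-2,5-dibromo-3-methylpent-2-en-1-yl carbonate
Product: 19 tert-butyl (2E)-2-bromo-5-[4-(2-methylpropoxy)-6,6-dimethyl-2-oxocyclohex-3-en-1-yl]-3-methylpent-2-en-1-yl carbonate (racemic), via lithium enolate 18 (not isolated)
Conditions: LDA, THF, –78 °C; then 17, DMPU, TBAI (10 mol %), –78 → 23 °C
Reagents that add atoms: none
Why: Stork–Danheiser kinetic α′-deprotonation and SN2 alkylation at the primary C–Br (in situ Finkelstein) joins the fragments through C6–C7; vinyl bromide and carbonate are inert, and the racemic C6 centre is erased in step 11.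

**Step 11**
Reactants: 19 tert-butyl (2E)-2-bromo-5-[4-(2-methylpropoxy)-6,6-dimethyl-2-oxocyclohex-3-en-1-yl]-3-methylpent-2-en-1-yl carbonate
Product: 21 (6R)-10-bromo-5,5,9-trimethyl-3-(2-methylpropoxy)spiro[5.5]undeca-2,9-dien-1-one, via TES enol ether 20 (not isolated)
Conditions: LDA, TESCl (in situ quench), THF, –78 °C; pentane, filter, concentrate; then Pd2(dba)3 (2.5 mol %), (S)-t-BuPHOX (6.25 mol %), TBAT (35 mol %), THF, 25 → 40 °C
Reagents that add atoms: none
Why: Proposed new method: an enantioselective ring-closing Tsuji–Trost allylation in which Pd(0)/(S)-t-BuPHOX ionises the tetrasubstituted 2-bromoallyl carbonate (faster than insertion into the hindered C(sp2)–Br bond), the tert-butoxide released after loss of CO2 (started by catalytic fluoride) unmasks the fully substituted enolate, and the tethered enolate carbon C6 attacks the CH2 terminus C11 of the 2-bromo-π-allyl (six-ring closure is the only geometrically feasible C-alkylation) on the face selected by the ligand, closing ring B and setting the spiro quaternary centre as (6R); the closest known reaction is the intermolecular Pd/PHOX asymmetric allylic alkylation of silyl enol ethers with allyl carbonates, and this endo-type intramolecular variant on a 2-halo tetrasubstituted allyl has not been shown.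

**Step 12**
Reactants: 21 (6R)-10-bromo-5,5,9-trimethyl-3-(2-methylpropoxy)spiro[5.5]undeca-2,9-dien-1-one
Product: 23 (6R)-10-bromo-1,5,5,9-tetramethylspiro[5.5]undeca-1,9-dien-3-one, via tertiary alcohol 22 (not isolated)
Conditions: MeLi, CeCl3, THF, –78 → 0 °C; then 1 M HCl, 23 °C
Reagents that add atoms: methyllithium ([Li]C)
Why: 1,2-Addition of the organocerium reagent to the hindered carbonyl, then acid hydrolysis of the enol ether and β-elimination (Stork–Danheiser transposition) give the transposed enone; the vinyl bromide does not exchange and C6 is untouched (the descriptor stays R because C1 still outranks C5).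

**Step 13**
Reactants: 23 (6R)-10-bromo-1,5,5,9-tetramethylspiro[5.5]undeca-1,9-dien-3-one
Product: 25 (4S,6S)-4,10-dibromo-1,5,5,9-tetramethylspiro[5.5]undeca-1,9-dien-3-one, via TMS dienol ether 24 (not isolated)
Conditions: LDA, TMSCl, THF, –78 °C; then NBS, THF, –78 °C
Reagents that add atoms: N-bromosuccinimide (O=C1CCC(=O)N1Br)
Why: Kinetic α′-enolisation (C4 is the only α′ site) trapped as the silyl dienol ether, then electrophilic bromination by NBS on the face syn to C11 and anti to the bulkier C7–C8 arm of ring B, sets (4S) with Br cis to C11; the bromide can neither eliminate nor be displaced because C5 is quaternary.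

**Step 14**
Reactants: 25 (4S,6S)-4,10-dibromo-1,5,5,9-tetramethylspiro[5.5]undeca-1,9-dien-3-one
Product: 26 (3R,4S,6S)-4,10-dibromo-1,5,5,9-tetramethylspiro[5.5]undeca-1,9-dien-3-ol
Conditions: DIBAL-H, CH2Cl2, –78 °C; Rochelle salt
Reagents that add atoms: none
Why: 1,2-Reduction of the enone from the less hindered equatorial direction, anti to the C4–Br bond (Felkin–Anh/Cornforth) and to the axial C5 methyl, gives the cis-bromohydrin (3R) with axial OH.

**Step 15**
Reactants: 26 (3R,4S,6S)-4,10-dibromo-1,5,5,9-tetramethylspiro[5.5]undeca-1,9-dien-3-ol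
Product: 28 (3S,4S,6S)-4,10-dibromo-1,5,5,9-tetramethylspiro[5.5]undeca-1,9-dien-3-ol, via formate ester 27 (not isolated)
Conditions: PPh3, DIAD, HCO2H, THF, 0 → 23 °C; then NaHCO3, MeOH, 23 °C
Reagents that add atoms: formic acid (OC=O)
Why: Mitsunobu reaction: SN2 displacement of the axial oxyphosphonium by formate inverts C3 to (3S) (OH trans to Br), and the labile formate is removed by mild methanolysis that does not close the trans-bromohydrin to an epoxide.

**Compound list**
1 | acetone | CC(C)=O | starting material
2 | diacetone alcohol (4-hydroxy-4-methylpentan-2-one) | CC(=O)CC(C)(C)O | intermediate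
3 | mesityl oxide (4-methylpent-3-en-2-one) | CC(=O)C=C(C)C | intermediate
4 | malonic acid | OC(=O)CC(O)=O | starting material
5 | dimethyl malonate | COC(=O)CC(=O)OC | intermediate
6 | dimethyl 2-(2-methyl-4-oxopentan-2-yl)malonate (Michael adduct) | COC(=O)C(C(=O)OC)C(C)(C)CC(C)=O | intermediate
7 | methyl 2,2-dimethyl-4,6-dioxocyclohexane-1-carboxylate | COC(=O)C1C(=O)CC(=O)CC1(C)C | intermediate
8 | 2,2-dimethyl-4,6-dioxocyclohexane-1-carboxylic acid (keto acid) | OC(=O)C1C(=O)CC(=O)CC1(C)C | intermediate
9 | dimedone (5,5-dimethylcyclohexane-1,3-dione) | O=C1CC(=O)CC(C)(C)C1 | intermediate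
10 | 3-(2-methylpropoxy)-5,5-dimethylcyclohex-2-en-1-one | O=C1C=C(OCC(C)C)CC(C)(C)C1 | intermediate
11 | 4-bromobut-1-yne | C#CCCBr | starting material
12 | lithium 4-bromobut-1-yn-1-ide (lithium acetylide) | [Li+].[C-]#CCCBr | intermediate
13 | methyl 5-bromopent-2-ynoate | COC(=O)C#CCCBr | intermediate
14 | lithium [(1E)-4-bromo-1-(methoxycarbonyl)-2-methylbut-1-en-1-yl](methyl)cuprate (alkenylcuprate) | [Li+].BrCC/C(C)=C(/[Cu-]C)C(=O)OC | intermediate
15 | methyl (2E)-2,5-dibromo-3-methylpent-2-enoate | BrCC/C(C)=C(/Br)C(=O)OC | intermediate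
16 | (2E)-2,5-dibromo-3-methylpent-2-en-1-ol | BrCC/C(C)=C(/Br)CO | intermediate
17 | tert-butyl (2E)-2,5-dibromo-3-methylpent-2-en-1-yl carbonate | BrCC/C(C)=C(/Br)COC(=O)OC(C)(C)C | intermediate
18 | lithium enolate of 10 (lithium 5-(2-methylpropoxy)-3,3-dimethylcyclohexa-1,5-dien-1-olate) | [Li+].[O-]C1=CC(C)(C)CC(OCC(C)C)=C1 | intermediate
19 | tert-butyl (2E)-2-bromo-5-[4-(2-methylpropoxy)-6,6-dimethyl-2-oxocyclohex-3-en-1-yl]-3-methylpent-2-en-1-yl carbonate (racemic) | O=C1C=C(OCC(C)C)CC(C)(C)C1CC/C(C)=C(/Br)COC(=O)OC(C)(C)C | intermediate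
20 | tert-butyl (2E)-2-bromo-3-methyl-5-[4-(2-methylpropoxy)-6,6-dimethyl-2-(triethylsilyloxy)cyclohexa-1,3-dien-1-yl]pent-2-en-1-yl carbonate (TES enol ether) | CC[Si](CC)(CC)OC1=C(CC/C(C)=C(/Br)COC(=O)OC(C)(C)C)C(C)(C)CC(OCC(C)C)=C1 | intermediate
21 | (6R)-10-bromo-5,5,9-trimethyl-3-(2-methylpropoxy)spiro[5.5]undeca-2,9-dien-1-one | O=C1C=C(OCC(C)C)CC(C)(C)[C@]12CCC(C)=C(Br)C2 | intermediate
22 | (6R)-10-bromo-1,5,5,9-tetramethyl-3-(2-methylpropoxy)spiro[5.5]undeca-2,9-dien-1-ol (tertiary alcohol, C1 epimers) | CC1(O)C=C(OCC(C)C)CC(C)(C)[C@]12CCC(C)=C(Br)C2 | intermediate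
23 | (6R)-10-bromo-1,5,5,9-tetramethylspiro[5.5]undeca-1,9-dien-3-one | CC1=CC(=O)CC(C)(C)[C@]12CCC(C)=C(Br)C2 | intermediate
24 | (6S)-10-bromo-1,5,5,9-tetramethyl-3-(trimethylsilyloxy)spiro[5.5]undeca-1,3,9-triene (TMS dienol ether) | CC1=CC(O[Si](C)(C)C)=CC(C)(C)[C@]12CCC(C)=C(Br)C2 | intermediate
25 | (4S,6S)-4,10-dibromo-1,5,5,9-tetramethylspiro[5.5]undeca-1,9-dien-3-one | CC1=CC(=O)[C@@H](Br)C(C)(C)[C@]12CCC(C)=C(Br)C2 | intermediate
26 | (3R,4S,6S)-4,10-dibromo-1,5,5,9-tetramethylspiro[5.5]undeca-1,9-dien-3-ol (cis-bromohydrin) | CC1=C[C@@H](O)[C@@H](Br)C(C)(C)[C@]12CCC(C)=C(Br)C2 | intermediate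
27 | (3S,4S,6S)-4,10-dibromo-1,5,5,9-tetramethylspiro[5.5]undeca-1,9-dien-3-yl formate | CC1=C[C@H](OC=O)[C@@H](Br)C(C)(C)[C@]12CCC(C)=C(Br)C2 | intermediate
28 | (3S,4S,6S)-4,10-dibromo-1,5,5,9-tetramethylspiro[5.5]undeca-1,9-dien-3-ol | CC1=C[C@H](O)[C@@H](Br)C(C)(C)[C@]12CCC(C)=C(Br)C2 | target

**Totals**
Total step count: 15.
Longest linear sequence: 10 steps (steps 6–15 from 11; the ring-A branch, steps 2–5 then 10–15, is equally long).

**Steps most likely to fail**

Step 11 (the new Pd spirocyclisation). Ionisation of a tetrasubstituted allylic carbonate may be slow, Pd may insert into the vinyl C–Br bond, and the level and sense of asymmetric induction are untested. The (S)-ligand is chosen by analogy with intermolecular PHOX allylations; the (R)-ligand would be used if the tether reverses the sense. The fallback is a classical Stork–Danheiser spiro-annulation followed by resolution. It sets out from 10 and 16: PBr3 converts 16 into (2E)-1,2,5-tribromo-3-methylpent-2-ene F1. The lithium enolate of 10 is alkylated by the allylic bromide of F1 to give 6-[(2E)-2,5-dibromo-3-methylpent-2-en-1-yl]-3-(2-methylpropoxy)-5,5-dimethylcyclohex-2-en-1-one F2. A second equivalent of LDA closes ring B by intramolecular alkylation to give racemic 10-bromo-5,5,9-trimethyl-3-(2-methylpropoxy)spiro[5.5]undeca-2,9-dien-1-one F3. Preparative chiral SFC separates 21 from its (6S)-enantiomer F4, and the route is rejoined at 21.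

Step 13 (C4 bromination). The two ring-B methylenes flanking C6 differ only modestly, so kinetic face selection at C4 may be low. The fallback replaces kinetic control by equilibration and recycling. It sets out from 23: the lithium enolate is brominated without relying on face selection, giving 25 together with its C4 epimer, (4R,6S)-4,10-dibromo-1,5,5,9-tetramethylspiro[5.5]undeca-1,9-dien-3-one F5. The epimers are separated by chromatography, and F5 is re-equilibrated with catalytic DBU (C4–H is acidic and no elimination is possible) and recycled. The route is rejoined at 25.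

Step 15 (Mitsunobu inversion). The carbinol is flanked by CHBr and a trisubstituted alkene, so elimination or SN2′ may compete. The fallback omits the inversion: it sets out from 25, which is reduced under Luche conditions (NaBH4, CeCl3·7H2O, MeOH, –78 °C), where the small hydride can add axially to give 28 directly. 28 is separated from 26, and 26 is recycled to 25 by Dess–Martin oxidation. The route is rejoined at 28, and no compound outside the list is made (F0).

**Further compounds**
F1 | step 11 | (2E)-1,2,5-tribromo-3-methylpent-2-ene | BrCC/C(C)=C(/Br)CBr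
F2 | step 11 | 6-[(2E)-2,5-dibromo-3-methylpent-2-en-1-yl]-3-(2-methylpropoxy)-5,5-dimethylcyclohex-2-en-1-one (racemic) | O=C1C=C(OCC(C)C)CC(C)(C)C1C/C(Br)=C(/C)CCBr
F3 | step 11 | racemic 10-bromo-5,5,9-trimethyl-3-(2-methylpropoxy)spiro[5.5]undeca-2,9-dien-1-one | O=C1C=C(OCC(C)C)CC(C)(C)C12CCC(C)=C(Br)C2
F4 | step 11 | (6S)-10-bromo-5,5,9-trimethyl-3-(2-methylpropoxy)spiro[5.5]undeca-2,9-dien-1-one | O=C1C=C(OCC(C)C)CC(C)(C)[C@@]12CCC(C)=C(Br)C2
F5 | step 13 | (4R,6S)-4,10-dibromo-1,5,5,9-tetramethylspiro[5.5]undeca-1,9-dien-3-one | CC1=CC(=O)[C@H](Br)C(C)(C)[C@]12CCC(C)=C(Br)C2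
F0 | step 15 | none | none
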